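A direct plan would build the open chain C1–C16 linearly (chain alcohol, Wittig olefination, allylic bromide, auxiliary-controlled alkylation for C4, malonate homologation) to the γ,δ-unsaturated β-keto ester A1. It would then turn the C3 ketone into the hydroperoxy methyl ketal A2 and close the 1,2-dioxane by 6-exo peroxymercuration–demercuration onto the C6=C7 alkene to the methoxy peroxyketal A3, followed by saponification and ketal hydrolysis.
Weak step 1, the ring closure with a stoichiometric divalent mercury salt: it would set the quaternary peroxide carbon C6 only through a chair preference between a methyl group and a primary alkyl branch, and the borohydride demercuration would pass through a β-peroxy alkyl radical that can close to an epoxide.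
Weak step 2, the handling of C3: ketone, dimethyl ketal, hydroperoxy ketal, methoxy peroxyketal, hemiketal. These are four changes that build no skeletal bond and end with acid hydrolysis of a peroxyketal beside a latent β-keto acid.
Weak step 3, the run-up: about nine linear steps before any O–O bond is present, with ester → alcohol → bromide changes and an auxiliary that is put on and taken off only to set C4.

Retrosynthetic overview
1. Key disconnection: the C6–CH3 bond. The quaternary peroxide carbon C6 would be made last, by methyl transfer to a cyclic peroxycarbenium ion generated from a bicyclic ozonide (2,3,7-trioxabicyclo[2.2.1]heptane) in which C3 and C6 are both ketal carbons joined by O1–O2 and by an ether bridge.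
2. The ozonide would come in one step from a 1,4-diketone (C3=O, C6=O) and H2O2, which forms both C–O bonds of the later 1,2-dioxane ring (O2–C3 and O1–C6) by ketalisation, without an alkene and without mercury.
3. The ring segment C3–C4(CH3)–C5–C6 is (R)-methylsuccinic acid at the diketone oxidation level: its two carboxyl carbons become the peroxide-bearing carbons C3 and C6 and its stereocentre becomes C4. The C7–C16 chain with C8 comes from (S)-3-bromo-2-methylpropan-1-ol.
4. Ring order: the trioxabicycle (1,2-dioxane plus ether bridge) is closed first and the bridge is then opened at C6, which releases the C3 hemiketal directly. C6 is set by axial methyl delivery trans to the C4 methyl group, both ozonide diastereomers converge, and C3 settles thermodynamically.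
5. The design avoids the mercury cyclisation, the chain of ketal exchanges with its final peroxyketal hydrolysis, the auxiliary and most of the linear run-up (8 steps, longest linear sequence 7).

Key step: step 8

Remarks on the chemistry: atom numbers are those of the target (C1 = CO2H, C3 = hemiketal carbon, C4 = ring CH(CH3), C6 = quaternary peroxide carbon, C8 = side-chain CH(CH3), O1/O2 = peroxide oxygens on C6/C3); "bridge oxygen" is the ether oxygen O7 of the ozonide. Assumption: compounds 13–16 are carried as mixtures at their ketal carbons (bridgehead pair of the ozonide, C3 of 15 and 16), because these centres are erased or equilibrated in step 8.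

Step 1
Reactants: 1 (7-bromoheptyl)benzene; 2 (S)-3-bromo-2-methylpropan-1-ol
Product: 4 (R)-2-methyl-10-phenyldecan-1-ol, via (7-phenylheptyl)magnesium bromide 3 (not isolated)
Conditions: 1 (2.4 equiv), Mg, THF, 40 °C; then 2, Li2CuCl4 (cat.), THF, −78 °C → rt; aq. NH4Cl
Reagents that add atoms: none
Why: Copper-catalysed sp3–sp3 Grignard cross-coupling (Kochi-type) should displace the primary bromide of 2 while the first equivalent of 3 holds the hydroxyl group as its magnesium alkoxide; the stereocentre of 2 is not touched and becomes C8 (R) of the target.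

Step 2
Reactants: 4 (R)-2-methyl-10-phenyldecan-1-ol
Product: 5 [(9R)-10-bromo-9-methyldecyl]benzene
Conditions: CBr4, PPh3, CH2Cl2, 0 °C → rt
Reagents that add atoms: carbon tetrabromide, BrC(Br)(Br)Br
Why: Appel bromination should convert the primary alcohol into the bromide by SN2 displacement of the oxyphosphonium group under neutral conditions, one carbon away from the C8 stereocentre, which is therefore retained.

Step 3
Reactants: 6 (2R)-2-methylbutanedioic acid ((R)-methylsuccinic acid)
Product: 7 (3R)-3-methyloxolane-2,5-dione ((R)-methylsuccinic anhydride)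
Conditions: AcCl (neat), 50 °C; evaporate
Reagents that add atoms: none
Why: Dehydrative cyclisation of the 1,4-diacid through the mixed acetic anhydride should give the five-membered cyclic anhydride under acidic, base-free conditions, so the α-stereocentre (the later C4) should not epimerise.

Step 4
Reactants: 5 [(9R)-10-bromo-9-methyldecyl]benzene; 7 (3R)-3-methyloxolane-2,5-dione
Product: 9 (2R,6R)-2,6-dimethyl-4-oxo-14-phenyltetradecanoic acid, via the Grignard reagent 8 (not isolated)
Conditions: 5, Mg, THF, 45 °C; slow addition to 7 (1.5 equiv), THF, −78 → −30 °C; 1 M HCl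
Reagents that add atoms: none
Why: Acylation of a Grignard reagent by a cyclic anhydride: 8 should attack the less hindered carbonyl group of 7 (the one next to CH2, the later C6) and the magnesium carboxylate released on ring opening should prevent a second addition, so that the two carbonyl carbons of the chiral-pool anhydride become C6 (ketone) and C3 (acid) and its untouched stereocentre becomes C4 (R).

Step 5
Reactants: 9 (2R,6R)-2,6-dimethyl-4-oxo-14-phenyltetradecanoic acid; 10 potassium 3-methoxy-3-oxopropanoate (potassium methyl malonate)
Product: 12 methyl (4R,8R)-4,8-dimethyl-3,6-dioxo-16-phenylhexadecanoate, via the acyl imidazolide 11 (not isolated)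
Conditions: 1,1'-carbonyldiimidazole, THF, rt; then 10, MgCl2, Et3N, MeCN, rt; aq. HCl; used at once
Reagents that add atoms: none
Why: Masamune–Brooks homologation: the acyl imidazolide should C-acylate the magnesium enolate of the malonate half ester and loss of CO2 gives the β-keto ester under near-neutral conditions that should leave the α-methyl centre C4 intact.

Step 6
Reactants: 12 methyl (4R,8R)-4,8-dimethyl-3,6-dioxo-16-phenylhexadecanoate
Product: 13 methyl 2-[(6R)-6-methyl-4-[(2R)-2-methyl-10-phenyldecyl]-2,3,7-trioxabicyclo[2.2.1]heptan-1-yl]acetate (two bridgehead diastereomers, 6-methyl syn or anti to O7)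
Conditions: H2O2 (anhydrous ethereal solution, 1.5 equiv), camphorsulfonic acid (cat.), MgSO4, Et2O, 0 °C → rt; NaHCO3
Reagents that add atoms: hydrogen peroxide, OO
Why: Acid-catalysed peroxidative double ketalisation of a 1,4-diketone (ozone-free ozonide synthesis): H2O2 should add to the C6 ketone, the geminal hydroxy hydroperoxide closes onto the C3 ketone to the cyclic bis(peroxyhemiketal), and loss of water between the two hemiketal hydroxyls closes the ether bridge, so that O1–C6 and O2–C3 are both formed here and the bridgehead configuration needs no control.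

Step 7
Reactants: 13 methyl 2-[(6R)-6-methyl-4-[(2R)-2-methyl-10-phenyldecyl]-2,3,7-trioxabicyclo[2.2.1]heptan-1-yl]acetate
Product: 14 2-[(6R)-6-methyl-4-[(2R)-2-methyl-10-phenyldecyl]-2,3,7-trioxabicyclo[2.2.1]heptan-1-yl]acetic acid (two bridgehead diastereomers)
Conditions: LiOH, THF/H2O, 0 °C → rt; cold dilute HCl to pH 4
Reagents that add atoms: lithium hydroxide, [Li+].[OH-]
Why: Saponification is placed on the ozonide because both peroxide-bearing carbons are quaternary ketal carbons without hydrogen, so Kornblum–DeLaMare-type fragmentation is not possible and the β-keto acid stays masked; ester hydrolysis beside a tetrasubstituted 1,2,4-trioxolane is a known reaction type.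

Step 8
Reactants: 14 2-[(6R)-6-methyl-4-[(2R)-2-methyl-10-phenyldecyl]-2,3,7-trioxabicyclo[2.2.1]heptan-1-yl]acetic acid
Product: 17 2-[(3S,4R,6S)-3-hydroxy-4,6-dimethyl-6-[(2R)-2-methyl-10-phenyldecyl]-1,2-dioxan-3-yl]acetic acid (target), via the cyclic peroxycarbenium ion 15 (not isolated), via the O-silyl peroxyketal 16 (not isolated)
Conditions: Me3Al (4 equiv), CH2Cl2, −78 °C; then Me3SiOSO2CF3 (1.2 equiv), −78 → −40 °C; aq. potassium sodium tartrate, then citric acid to pH 4
Reagents that add atoms: trimethylaluminium, C[Al](C)C
Why: Proposed new method: after Me3Al has turned CO2H into its aluminium carboxylate, Me3SiOSO2CF3 should silylate the most basic oxygen, the ether bridge O7, and break the C6–O7 bond of both diastereomers of 14 (C6 is the dialkyl-substituted ketal carbon, C3 is deactivated by its CH2CO2 group), which gives the ring-retained peroxycarbenium ion 15 that takes a methyl group from Me3Al to form the C6–CH3 bond. The closest known reaction types are the Lewis-acid C-alkylation of cyclic peroxyketals and ozonides through peroxycarbenium ions with silyl nucleophiles, the Me3Al/silyl triflate methylation of six-membered cyclic oxocarbenium ions, and the Me3Al C-10 methylation of artemisinin-type trioxanes, in which an O–O bond survives the reagent at low temperature. No ring is closed: the 1,2-dioxane ring already exists in the ozonide and is set free when the 1,2,4-trioxolane and oxolane rings are opened at C6–O7. C6 is the only new stereocentre and is controlled by the chiral-pool centre C4: in the half-chair cation with the C4 methyl group pseudo-equatorial the nucleophile should enter along the axial trajectory on the face away from that methyl group, so CH3 on C6 ends trans to CH3 on C4 (6S) whichever ozonide diastereomer reacts. C3 leaves the step as the silyl ketal 16 and, after aqueous acid, as the free hemiketal, which should settle as the 3S anomer with axial OH and equatorial CH2CO2H. The step needs ionisation at C6–O7 and not at a peroxide C–O bond, secured by the basicity of O7 and by the silyl cap that keeps the hemiketal oxygen from collapsing to the C3 ketone, and it needs methyl transfer to carbon to outrun attack of Me3Al on the O–O bond, favoured by −78 °C and by adding the silyl triflate last.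

Compound list
1 | (7-bromoheptyl)benzene | BrCCCCCCCc1ccccc1 | starting material
2 | (S)-3-bromo-2-methylpropan-1-ol | C[C@H](CBr)CO | starting material
3 | (7-phenylheptyl)magnesium bromide | Br[Mg]CCCCCCCc1ccccc1 | intermediate (not isolated)
4 | (R)-2-methyl-10-phenyldecan-1-ol | C[C@H](CCCCCCCCc1ccccc1)CO | intermediate
5 | [(9R)-10-bromo-9-methyldecyl]benzene | C[C@H](CCCCCCCCc1ccccc1)CBr | intermediate
6 | (2R)-2-methylbutanedioic acid ((R)-methylsuccinic acid) | C[C@H](CC(=O)O)C(=O)O | starting material
7 | (3R)-3-methyloxolane-2,5-dione ((R)-methylsuccinic anhydride) | C[C@@H]1CC(=O)OC1=O | intermediate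
8 | [(2R)-2-methyl-10-phenyldecyl]magnesium bromide | C[C@H](CCCCCCCCc1ccccc1)C[Mg]Br | intermediate (not isolated)
9 | (2R,6R)-2,6-dimethyl-4-oxo-14-phenyltetradecanoic acid | C[C@H](CCCCCCCCc1ccccc1)CC(=O)C[C@@H](C)C(=O)O | intermediate
10 | potassium 3-methoxy-3-oxopropanoate | COC(=O)CC(=O)[O-].[K+] | starting material
11 | 1-[(2R,6R)-2,6-dimethyl-4-oxo-14-phenyltetradecanoyl]-1H-imidazole | C[C@H](CCCCCCCCc1ccccc1)CC(=O)C[C@@H](C)C(=O)n1ccnc1 | intermediate (not isolated)
12 | methyl (4R,8R)-4,8-dimethyl-3,6-dioxo-16-phenylhexadecanoate | C[C@H](CCCCCCCCc1ccccc1)CC(=O)C[C@@H](C)C(=O)CC(=O)OC | intermediate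
13 | methyl 2-[(6R)-6-methyl-4-[(2R)-2-methyl-10-phenyldecyl]-2,3,7-trioxabicyclo[2.2.1]heptan-1-yl]acetate (both bridgehead diastereomers, 6-methyl syn or anti to O7) | COC(=O)CC12OOC(C[C@H](C)CCCCCCCCc3ccccc3)(O1)C[C@H]2C | intermediate
14 | 2-[(6R)-6-methyl-4-[(2R)-2-methyl-10-phenyldecyl]-2,3,7-trioxabicyclo[2.2.1]heptan-1-yl]acetic acid (both bridgehead diastereomers) | OC(=O)CC12OOC(C[C@H](C)CCCCCCCCc3ccccc3)(O1)C[C@H]2C | intermediate
15 | ring-retained peroxycarbenium ion: 1,2-dioxane ring with cationic C6 (O1=C6 oxonium form) bearing the (2R)-2-methyl-10-phenyldecyl group, (4R)-methyl, C3 as trimethylsilyl ketal carrying the CH2CO2AlMe2 group, triflate counter-ion (C3 epimers) | C[C@H](CCCCCCCCc1ccccc1)CC1=[O+]OC(O[Si](C)(C)C)(CC(=O)O[Al](C)C)[C@H](C)C1.[O-]S(=O)(=O)C(F)(F)F | intermediate (not isolated)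
16 | dimethylaluminium 2-[(4R,6S)-4,6-dimethyl-6-[(2R)-2-methyl-10-phenyldecyl]-3-[(trimethylsilyl)oxy]-1,2-dioxan-3-yl]acetate (C3 epimers) | C[C@H](CCCCCCCCc1ccccc1)C[C@@]1(C)C[C@@H](C)C(O[Si](C)(C)C)(CC(=O)O[Al](C)C)OO1 | intermediate (not isolated)
17 | 2-[(3S,4R,6S)-3-hydroxy-4,6-dimethyl-6-[(2R)-2-methyl-10-phenyldecyl]-1,2-dioxan-3-yl]acetic acid | C[C@H](CCCCCCCCc1ccccc1)C[C@@]1(C)C[C@@H](C)[C@](O)(CC(=O)O)OO1 | target

Total step count: 8. Longest linear sequence: 7 steps (1, 2, 4, 5, 6, 7, 8).

Steps most likely to fail

Step 8, the step that carries the label, is the riskiest. The ozonide may ionise at a peroxide C–O bond instead of the ether bridge. The silylated hemiketal may collapse to the open keto carbonyl oxide, so that methyl transfer loses its facial control. Me3Al may attack the O–O bond, the cation may undergo a Criegee-type 1,2-shift, or a second methyl group may enter at C3. The fallback uses established chemistry, sets out from 12 and comes back at 17. Wittig methylenation of 12 with Ph3P=CH2 (2.2 equiv, the first equivalent shields C3 as the β-keto ester enolate) should give methyl (4R,8R)-4,8-dimethyl-6-methylidene-3-oxo-16-phenylhexadecanoate F1. Mukaiyama–Isayama hydroperoxysilylation (Co(thd)2, bis(2,2,6,6-tetramethylheptane-3,5-dionato)cobalt, cat., O2, Et3SiH) should place the silylperoxy group on the tertiary carbon C6 and give methyl (4R,8R)-4,6,8-trimethyl-3-oxo-16-phenyl-6-[(triethylsilyl)peroxy]hexadecanoate F2 as both C6 epimers. Desilylation with dilute HCl in methanol lets the hydroperoxide close onto the C3 ketone to methyl 2-[(3S,4R,6S)-3-hydroxy-4,6-dimethyl-6-[(2R)-2-methyl-10-phenyldecyl]-1,2-dioxan-3-yl]acetate F3 and its C6 epimer, which would have to be separated by chromatography. The ester of F3 would be cleaved with pig liver esterase at pH 7. This fallback gives up control at C6 in exchange for precedented steps.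

Step 4 may fail through attack of the Grignard reagent at the carbonyl group next to the methyl-bearing carbon (wrong regioisomer), through a second addition to give a lactone, or through enolisation of the anhydride with erosion of C4. The fallback differentiates the two carboxyl groups before the C–C bond is made; it sets out from 8 (made from 5) and commercial dimethyl (R)-2-methylbutanedioate and comes back at 9. Monosaponification of the less hindered ester (KOH, 1 equiv, MeOH, 0 °C) should give (3R)-4-methoxy-3-methyl-4-oxobutanoic acid F4. Oxalyl chloride with catalytic DMF gives methyl (2R)-4-chloro-2-methyl-4-oxobutanoate F5. Acylation of 8 with F5 under Fe(acac)3 (tris(acetylacetonato)iron) catalysis at −78 °C should give methyl (2R,6R)-2,6-dimethyl-4-oxo-14-phenyltetradecanoate F6, and LiOH in THF/H2O returns 9.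

Step 6 may fail through acid-catalysed cyclodehydration of the 1,4-diketone to a furan (Paal–Knorr), intramolecular aldol addition of C2 to the C6 ketone, over-peroxidation to geminal bishydroperoxides or a bridged tetraoxane, or acid-induced enolisation toward C4. The fallback makes the same ozonide by cycloaddition instead of ketalisation; it sets out from 9 and comes back at 13. MeONH2·HCl in pyridine should give (2R,6R)-4-(methoxyimino)-2,6-dimethyl-14-phenyltetradecanoic acid F7. Masamune–Brooks homologation as in step 5 gives methyl (4R,8R)-6-(methoxyimino)-4,8-dimethyl-3-oxo-16-phenylhexadecanoate F8. Ozone in CH2Cl2 at −78 °C (intramolecular Griesbaum co-ozonolysis) should cleave the oxime ether to the C6 carbonyl oxide with loss of methyl nitrite, and the carbonyl oxide adds across the C3 ketone in a [3+2] cycloaddition to give 13.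

Further compounds
F1 | step 8 | methyl (4R,8R)-4,8-dimethyl-6-methylidene-3-oxo-16-phenylhexadecanoate | C[C@H](CCCCCCCCc1ccccc1)CC(=C)C[C@@H](C)C(=O)CC(=O)OC
F2 | step 8 | methyl (4R,8R)-4,6,8-trimethyl-3-oxo-16-phenyl-6-[(triethylsilyl)peroxy]hexadecanoate (C6 epimers) | C[C@H](CCCCCCCCc1ccccc1)CC(C)(OO[Si](CC)(CC)CC)C[C@@H](C)C(=O)CC(=O)OC
F3 | step 8 | methyl 2-[(3S,4R,6S)-3-hydroxy-4,6-dimethyl-6-[(2R)-2-methyl-10-phenyldecyl]-1,2-dioxan-3-yl]acetate | C[C@H](CCCCCCCCc1ccccc1)C[C@@]1(C)C[C@@H](C)[C@](O)(CC(=O)OC)OO1
F4 | step 4 | (3R)-4-methoxy-3-methyl-4-oxobutanoic acid | C[C@H](CC(=O)O)C(=O)OC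
F5 | step 4 | methyl (2R)-4-chloro-2-methyl-4-oxobutanoate | C[C@H](CC(=O)Cl)C(=O)OC
F6 | step 4 | methyl (2R,6R)-2,6-dimethyl-4-oxo-14-phenyltetradecanoate | C[C@H](CCCCCCCCc1ccccc1)CC(=O)C[C@@H](C)C(=O)OC
F7 | step 6 | (2R,6R)-4-(methoxyimino)-2,6-dimethyl-14-phenyltetradecanoic acid (E/Z mixture) | C[C@H](CCCCCCCCc1ccccc1)CC(=NOC)C[C@@H](C)C(=O)O
F8 | step 6 | methyl (4R,8R)-6-(methoxyimino)-4,8-dimethyl-3-oxo-16-phenylhexadecanoate (E/Z mixture) | C[C@H](CCCCCCCCc1ccccc1)CC(=NOC)C[C@@H](C)C(=O)CC(=O)OC
A1 | direct plan | methyl (4R,6E,8R)-4,6,8-trimethyl-3-oxo-16-phenylhexadec-6-enoate | C[C@H](CCCCCCCCc1ccccc1)/C=C(C)/C[C@@H](C)C(=O)CC(=O)OC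
A2 | direct plan | methyl (4R,6E,8R)-3-hydroperoxy-3-methoxy-4,6,8-trimethyl-16-phenylhexadec-6-enoate (C3 epimers) | C[C@H](CCCCCCCCc1ccccc1)/C=C(C)/C[C@@H](C)C(OC)(OO)CC(=O)OC
A3 | direct plan | methyl 2-[(4R,6S)-3-methoxy-4,6-dimethyl-6-[(2R)-2-methyl-10-phenyldecyl]-1,2-dioxan-3-yl]acetate (C3 epimers) | C[C@H](CCCCCCCCc1ccccc1)C[C@@]1(C)C[C@@H](C)C(OC)(CC(=O)OC)OO1
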